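(The constants are assumed; the result is computed.)

The constants were read out first, and the flask with them.

solid substrate 0.10 M; reagent 0.0700 M; time 15 h

    solid substrate ⇌ dissolved substrate, rate k1*(cs1 - [dissolved substrate]) while solid is left; crystals form when [dissolved substrate] > cs1 (cs1 = 3.6 mM, k1 = 0.0055 s⁻¹)
    dissolved substrate + reagent → target (k2 = 0.0064 M⁻¹ s⁻¹)
    2 dissolved substrate → side product (k3 = 0.0020 M⁻¹ s⁻¹)
    solid product ⇌ target, rate k4*(cs4 - [target]) while solid is left; crystals form when [target] > cs4 (cs4 = 1.2 mM, k4 = 0.0010 s⁻¹)
    reagent ⇌ dormant form (K5 = 0.55, k5 = 0.0018 s⁻¹)

- percentages count the solid substrate that a species holds: one side product counts as two
- target is meant together with its solid product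
- a doubled species enters its step squared and goes two at a time
- solid, in amounts per volume of the solution: solid substrate, solid product
- at the start none of the solid substrate is in solution
- run time (flask): 15 h

1. how much target and solid product together there is at 15 h, in percent of the solid substrate charged
2. the change that raises the amount of target and solid product together at 15 h, in percent of the solid substrate charged most ("none" if none brings more than 2 percentage points) (beta / alpha / zeta / epsilon / none)
3. amount of target and solid product together at 15 h, in percent of the solid substrate charged, after zeta

- beta: doubling the amount of reagent, all else as stated
- alpha: doubling the solubility in step 1, all else as stated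
- zeta: doubling the dissolution coefficient of step 1, all else as stated
- epsilon: doubling the solubility in step 4, all else as stated

Minutes of the meeting. I opened at the blackboard by calling reagent the limiting reagent, as its charge of 0.0700 M is smaller than the 0.10 M of solid substrate, so that target in this flask can reach 70.0%.

A colleague asked whether dissolution keeps up. I answered that step 1 can deliver 1069% by 15 h into a solution kept empty, if the solid never ran out, far more than that ceiling, and proposed holding c(dissolved substrate) at 3.6 mM while solid substrate is left.

A second colleague objected that reagent hides in the dormant form, leaving a free share of 0.645 in c(reagent) + c(dormant form). I replied that this pool therefore falls by a pseudo-first-order law with 0.0535 h⁻¹, which we named the pool constant: step 2's constant times the solubility times the free share. Its half-life of 13.0 h is much longer than the 0.11 h of step 5's forward rate alone, so I took the share as holding once step 5 has come to balance.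

Integrating the pool's rate, I committed to 38.6% for this flask. By the same law I reckoned 77.3% for doubling the reagent, while doubling the solubility doubles the pool constant and gave me 55.9%, which is less. Zeta does not enter the pool constant, and epsilon moves target between two forms counted together.

The forecast gave 37.7%, a little below my figure, named beta as best and gave 38.3% after zeta, on the ground that “dissolved substrate sits just under its solubility”.

The flask gives 37.6%, and 38.1% after zeta; the best change is beta, worth 36 percentage points against 18 points for alpha. At 15.0 h this flask holds reagent at 29.8% of its charge and dormant form at 0.0115 M, together 46.2% of the reagent charged, against 44.8% by the pool constant. For the neighbour flask left until 2.5 d, the pool constant gives 67.2%, and that flask reads 67.0%.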